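**Retrosynthetic overview**

- Numbering: C1 = methyl-bearing bridgehead, C2 = CH2, C3=C4(CHO), C5 = formyl-bearing bridgehead, C6 = side-chain carbon, C7 and C8 = CH2, C9 = acetoxy bridge, C1' = side-chain CH(CH3); ring A = C1-C2-C3-C4-C5-C9, ring B = C1-C8-C7-C6-C5-C9. The plan rests on one feature: the only ring alkene, C3=C4, lies in the three-carbon bridge C2-C3-C4 that spans the two quaternary bridgeheads C1 and C5 of ring B.
- Ring A is therefore closed last, by ring-closing metathesis across C3=C4 of a ring B cyclohexanone carrying a C1 allyl arm and a C5 3-silyloxyprop-1-en-2-yl arm held cis-1,3; C9 reduction, acetylation, desilylation and double oxidation follow.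
- The metathesis precursor comes from a carvone-type enone by reductive allylation at C1, then acylation, hydroxymethylation and methylenation at C5/C4.
- The enone (ring B) comes from an amine-catalysed Michael/aldol annulation of methyl 3-oxopentanoate with the one-carbon-homologated enal of (R)-citronellal, which supplies C1'.
- Ring order: ring B (step 3), then ring A (step 11).

Key step: step 11

Remark: the face assigned to the (S)-configured prolinol catalyst in step 3 follows the usual shielding model for (E)-iminium ions, and the γ-methyl stereocentre of the enal is assumed not to override it. Names of the bicyclic compounds use the numbering given above.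

**Step 1**
Reactants: 1 (R)-citronellal
Product: 2 (4R)-1-methoxy-4,8-dimethylnona-1,7-diene (E/Z mixture of the enol ether)
Conditions: MeOCH2PPh3Cl, KOt-Bu, THF, 0 °C; then 1, 0 °C to rt
Reagents that add atoms: (methoxymethyl)triphenylphosphonium chloride, COC[P+](c1ccccc1)(c1ccccc1)c1ccccc1.[Cl-]
Why: Wittig olefination with the methoxymethylene ylide adds the carbon that becomes C8; the citronellal stereocentre (future C1') is β to the carbonyl and is not touched.

**Step 2**
Reactants: 2 (4R)-1-methoxy-4,8-dimethylnona-1,7-diene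
Product: 3 (2E,4R)-4,8-dimethylnona-2,7-dienal
Conditions: Pd(OAc)2 (10 mol %), Cu(OAc)2 (2 equiv), NaHCO3, MeCN–H2O, rt
Reagents that add atoms: water, O
Why: Saegusa–Ito-type dehydrogenation of an enol ether: divalent palladium palladates C2, water opens the oxocarbenium ion and β-hydride loss should give the (E)-enal, whose β-carbon is the future C6; the isolated trisubstituted alkene is a far weaker ligand than the enol ether.

**Step 3**
Reactants: 3 (2E,4R)-4,8-dimethylnona-2,7-dienal; 4 methyl 3-oxopentanoate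
Product: 6 methyl (6S)-3-methyl-6-[(2R)-6-methylhept-5-en-2-yl]-2-oxocyclohex-3-ene-1-carboxylate (both C1 epimers), via Michael adduct 5 (not isolated)
Conditions: (S)-2-[diphenyl(trimethylsilyloxy)methyl]pyrrolidine (10 mol %), PhCO2H (10 mol %), toluene, rt; then TsOH·H2O (20 mol %), 40 °C
Reagents that add atoms: none
Why: Iminium-ion Michael addition followed by intramolecular aldol condensation (a Robinson-type 3+3 annulation): the ketoester methine (future C5) should add to the enal β-carbon on the face left open by the diphenyl(silyloxy)methyl group of the (S)-catalyst, which sets C6 under catalyst control, and the ethyl CH2 (future C1) then condenses with the aldehyde (future C8) to close ring B.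

**Step 4**
Reactants: 6 methyl (6S)-3-methyl-6-[(2R)-6-methylhept-5-en-2-yl]-2-oxocyclohex-3-ene-1-carboxylate
Product: 7 (5R)-2-methyl-5-[(2R)-6-methylhept-5-en-2-yl]cyclohex-2-en-1-one
Conditions: LiCl, H2O, DMSO, 150 °C
Reagents that add atoms: none
Why: Krapcho dealkoxycarbonylation (chloride attack on the methyl ester, loss of CO2) removes the ester under neutral conditions; C6 is β to the ketone and cannot epimerise.

**Step 5**
Reactants: 7 (5R)-2-methyl-5-[(2R)-6-methylhept-5-en-2-yl]cyclohex-2-en-1-one; 8 allyl bromide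
Product: 10 (2R,5R)-2-methyl-5-[(2R)-6-methylhept-5-en-2-yl]-2-(prop-2-en-1-yl)cyclohexan-1-one, via lithium enolate 9 (not isolated)
Conditions: LiBH(sec-Bu)3, THF, −78 °C; then 8, −78 to 0 °C
Reagents that add atoms: none
Why: Reductive alkylation: conjugate hydride addition at C8 gives the C9–C1 enolate regiospecifically, and axial attack of allyl bromide on the half-chair with the C6 side chain equatorial should place the allyl group cis to that side chain, the C1 configuration needed for bridging.

**Step 6**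
Reactants: 10 (2R,5R)-2-methyl-5-[(2R)-6-methylhept-5-en-2-yl]-2-(prop-2-en-1-yl)cyclohexan-1-one; 11 (tert-butyldimethylsilyloxy)acetaldehyde
Product: 13 (2R,5S)-6-[2-(tert-butyldimethylsilyloxy)-1-hydroxyethyl]-2-methyl-5-[(2R)-6-methylhept-5-en-2-yl]-2-(prop-2-en-1-yl)cyclohexan-1-one (epimers at C6 plus carbinol carbon), via lithium enolate 12 (not isolated)
Conditions: LiN(i-Pr)2, THF, −78 °C; then 11; H2O
Reagents that add atoms: none
Why: Aldol addition: C1 is quaternary, so the amide base can enolise only toward C5, and the α-silyloxy aldehyde attaches the C4 unit; the two new stereocentres are erased in steps 7 and 8.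

**Step 7**
Reactants: 13 (2R,5S)-6-[2-(tert-butyldimethylsilyloxy)-1-hydroxyethyl]-2-methyl-5-[(2R)-6-methylhept-5-en-2-yl]-2-(prop-2-en-1-yl)cyclohexan-1-one
Product: 14 (2R,5S)-6-[(tert-butyldimethylsilyloxy)acetyl]-2-methyl-5-[(2R)-6-methylhept-5-en-2-yl]-2-(prop-2-en-1-yl)cyclohexan-1-one (C6 epimers plus enol forms)
Conditions: Dess–Martin periodinane, CH2Cl2, 0 °C to rt
Reagents that add atoms: none
Why: Dess–Martin oxidation of a β-hydroxy ketone gives the 1,3-diketone without touching the silyl ether or the alkenes.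

**Step 8**
Reactants: 14 (2R,5S)-6-[(tert-butyldimethylsilyloxy)acetyl]-2-methyl-5-[(2R)-6-methylhept-5-en-2-yl]-2-(prop-2-en-1-yl)cyclohexan-1-one
Product: 15 (2S,3S,6R)-2-[(tert-butyldimethylsilyloxy)acetyl]-2-(hydroxymethyl)-6-methyl-3-[(2R)-6-methylhept-5-en-2-yl]-6-(prop-2-en-1-yl)cyclohexan-1-one
Conditions: HCHO (37 % aq.), Et3N (cat.), THF, 0 °C to rt
Reagents that add atoms: formaldehyde, C=O
Why: Amine-catalysed aldol addition of the diketone enolate to formaldehyde at the doubly activated C5: allylic strain with the planar enolate should turn the C6 side chain pseudo-axial so that formaldehyde adds to the opposite face, leaving the acyl arm cis to the side chain and to the C1 allyl group.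

**Step 9**
Reactants: 15 (2S,3S,6R)-2-[(tert-butyldimethylsilyloxy)acetyl]-2-(hydroxymethyl)-6-methyl-3-[(2R)-6-methylhept-5-en-2-yl]-6-(prop-2-en-1-yl)cyclohexan-1-one
Product: 16 (2S,3S,6R)-2-[(tert-butyldimethylsilyloxy)acetyl]-2-[(tert-butyldimethylsilyloxy)methyl]-6-methyl-3-[(2R)-6-methylhept-5-en-2-yl]-6-(prop-2-en-1-yl)cyclohexan-1-one
Conditions: TBSCl, imidazole, DMF, rt
Reagents that add atoms: tert-butyldimethylsilyl chloride, CC(C)(C)[Si](C)(C)Cl
Why: Silylation of the primary alcohol blocks retro-aldol loss of formaldehyde; both primary oxygens now carry the same group, since they are unmasked and oxidised together at the end.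

**Step 10**
Reactants: 16 (2S,3S,6R)-2-[(tert-butyldimethylsilyloxy)acetyl]-2-[(tert-butyldimethylsilyloxy)methyl]-6-methyl-3-[(2R)-6-methylhept-5-en-2-yl]-6-(prop-2-en-1-yl)cyclohexan-1-one
Product: 17 (2S,3S,6R)-2-[3-(tert-butyldimethylsilyloxy)prop-1-en-2-yl]-2-[(tert-butyldimethylsilyloxy)methyl]-6-methyl-3-[(2R)-6-methylhept-5-en-2-yl]-6-(prop-2-en-1-yl)cyclohexan-1-one
Conditions: Cp2Ti(μ-Cl)(μ-CH2)AlMe2, pyridine, THF–toluene, −40 to 0 °C
Reagents that add atoms: Tebbe reagent Cp2Ti(μ-Cl)(μ-CH2)AlMe2, C[Al-]1(C)C[Ti]([Cl+]1)(C1C=CC=C1)C1C=CC=C1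
Why: Tebbe methylenation through an oxatitanacyclobutane is non-basic, which avoids cleavage of the non-enolisable 1,3-diketone, and should select the α-silyloxy C4 ketone over the C9 carbonyl, which is flanked by two quaternary carbons.

**Step 11**
Reactants: 17 (2S,3S,6R)-2-[3-(tert-butyldimethylsilyloxy)prop-1-en-2-yl]-2-[(tert-butyldimethylsilyloxy)methyl]-6-methyl-3-[(2R)-6-methylhept-5-en-2-yl]-6-(prop-2-en-1-yl)cyclohexan-1-one
Product: 18 (1R,5S,6S)-4,5-bis[(tert-butyldimethylsilyloxy)methyl]-1-methyl-6-[(2R)-6-methylhept-5-en-2-yl]bicyclo[3.3.1]non-3-en-9-one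
Conditions: second-generation Grubbs catalyst (H2IMes)(PCy3)Cl2Ru=CHPh (10 mol %), toluene (2 mM), 80 °C
Reagents that add atoms: none
Why: The ruthenium benzylidene should first exchange onto the only monosubstituted alkene, the C1 allyl group, to give the C3 alkylidene, which adds across the 1,1-disubstituted C4 alkene; cycloreversion of the ruthenacyclobutane forms C3=C4 and passes on Ru=CH2, so ethylene is the only co-product. The closest known reaction type is ring-closing metathesis of cyclohexanones with cis-1,3 allyl and alkenyl arms to bicyclo[3.3.1]nonenones. Ring A closes as a six-membered ring from an octa-1,7-diene unit running through C3, C2, C1, C9, C5 and C4, with the new alkene endocyclic in the three-carbon bridge; this needs the ring B chair with both arms axial, which the planar C9 carbonyl between them makes reachable. No stereocentre is formed, the ring alkene can only be cis, and C4 already carries its oxygenated carbon. The step needs chemoselectivity among three alkenes and closure in preference to intermolecular coupling: the trisubstituted side-chain alkene is a poor partner and could only close a ten-membered ring from C3, the cis-1,3 relation of the arms was fixed in steps 5 and 8, and high dilution suppresses dimerisation.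

**Step 12**
Reactants: 18 (1R,5S,6S)-4,5-bis[(tert-butyldimethylsilyloxy)methyl]-1-methyl-6-[(2R)-6-methylhept-5-en-2-yl]bicyclo[3.3.1]non-3-en-9-one
Product: 19 (1R,5S,6S,9R)-4,5-bis[(tert-butyldimethylsilyloxy)methyl]-1-methyl-6-[(2R)-6-methylhept-5-en-2-yl]bicyclo[3.3.1]non-3-en-9-ol
Conditions: LiAlH4, Et2O, −20 to 0 °C
Reagents that add atoms: none
Why: Hydride reduction of the bridging ketone: attack should come over the flattened C2–C3=C4 bridge and not over ring B, whose axial hydrogens at C6 and C8 screen the other face, so the C9 oxygen ends up anti to the alkene bridge (9R).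

**Step 13**
Reactants: 19 (1R,5S,6S,9R)-4,5-bis[(tert-butyldimethylsilyloxy)methyl]-1-methyl-6-[(2R)-6-methylhept-5-en-2-yl]bicyclo[3.3.1]non-3-en-9-ol
Product: 20 (1R,5S,6S,9R)-4,5-bis[(tert-butyldimethylsilyloxy)methyl]-1-methyl-6-[(2R)-6-methylhept-5-en-2-yl]bicyclo[3.3.1]non-3-en-9-yl acetate
Conditions: Ac2O, DMAP, pyridine, 50 °C
Reagents that add atoms: acetic anhydride, CC(=O)OC(C)=O
Why: DMAP-catalysed acylation of the only free hydroxyl; the hindered secondary alcohol is expected to need warming.

**Step 14**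
Reactants: 20 (1R,5S,6S,9R)-4,5-bis[(tert-butyldimethylsilyloxy)methyl]-1-methyl-6-[(2R)-6-methylhept-5-en-2-yl]bicyclo[3.3.1]non-3-en-9-yl acetate
Product: 21 (1R,5S,6S,9R)-4,5-bis(hydroxymethyl)-1-methyl-6-[(2R)-6-methylhept-5-en-2-yl]bicyclo[3.3.1]non-3-en-9-yl acetate
Conditions: HF·pyridine, pyridine, THF, 0 °C to rt
Reagents that add atoms: none
Why: Fluoride-induced desilylation removes both silyl ethers at once; the buffered acidic medium should avoid the base-induced acetyl shift from O9 to the neighbouring C5 hydroxymethyl group.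

**Step 15**
Reactants: 21 (1R,5S,6S,9R)-4,5-bis(hydroxymethyl)-1-methyl-6-[(2R)-6-methylhept-5-en-2-yl]bicyclo[3.3.1]non-3-en-9-yl acetate
Product: 22 (1R,5R,6S,9R)-4,5-diformyl-1-methyl-6-[(2R)-6-methylhept-5-en-2-yl]bicyclo[3.3.1]non-3-en-9-yl acetate (CNP0299929.2)
Conditions: (COCl)2, DMSO, CH2Cl2, −78 °C; then Et3N, −78 to 0 °C
Reagents that add atoms: none
Why: Swern oxidation activates both primary alcohols before base is added, so no lactol can form between them; C5 has no α-hydrogen, so the β-acetoxy aldehyde cannot eliminate.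

**Compound list**

1 | (R)-citronellal, (3R)-3,7-dimethyloct-6-enal | O=CC[C@H](C)CCC=C(C)C | starting material
2 | (4R)-1-methoxy-4,8-dimethylnona-1,7-diene (E/Z mixture) | COC=CC[C@H](C)CCC=C(C)C | intermediate
3 | (2E,4R)-4,8-dimethylnona-2,7-dienal | O=C/C=C/[C@H](C)CCC=C(C)C | intermediate
4 | methyl 3-oxopentanoate | CCC(=O)CC(=O)OC | starting material
5 | methyl (3S,4R)-4,8-dimethyl-3-(2-oxoethyl)-2-propanoylnon-7-enoate (Michael adduct, both C2 epimers) | CCC(=O)C(C(=O)OC)[C@@H](CC=O)[C@H](C)CCC=C(C)C | intermediate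
6 | methyl (6S)-3-methyl-6-[(2R)-6-methylhept-5-en-2-yl]-2-oxocyclohex-3-ene-1-carboxylate (both C1 epimers) | COC(=O)C1C(=O)C(C)=CC[C@H]1[C@H](C)CCC=C(C)C | intermediate
7 | (5R)-2-methyl-5-[(2R)-6-methylhept-5-en-2-yl]cyclohex-2-en-1-one | O=C1C(C)=CC[C@@H]([C@H](C)CCC=C(C)C)C1 | intermediate
8 | allyl bromide, 3-bromoprop-1-ene | C=CCBr | starting material
9 | lithium (5R)-2-methyl-5-[(2R)-6-methylhept-5-en-2-yl]cyclohex-1-en-1-olate | [Li]OC1=C(C)CC[C@@H]([C@H](C)CCC=C(C)C)C1 | intermediate
10 | (2R,5R)-2-methyl-5-[(2R)-6-methylhept-5-en-2-yl]-2-(prop-2-en-1-yl)cyclohexan-1-one | O=C1[C@@](C)(CC=C)CC[C@@H]([C@H](C)CCC=C(C)C)C1 | intermediate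
11 | (tert-butyldimethylsilyloxy)acetaldehyde | O=CCO[Si](C)(C)C(C)(C)C | starting material
12 | lithium (3S,6R)-6-methyl-3-[(2R)-6-methylhept-5-en-2-yl]-6-(prop-2-en-1-yl)cyclohex-1-en-1-olate | [Li]OC1=C[C@H]([C@H](C)CCC=C(C)C)CC[C@]1(C)CC=C | intermediate
13 | (2R,5S)-6-[2-(tert-butyldimethylsilyloxy)-1-hydroxyethyl]-2-methyl-5-[(2R)-6-methylhept-5-en-2-yl]-2-(prop-2-en-1-yl)cyclohexan-1-one (epimers at C6 and at the carbinol carbon) | O=C1[C@@](C)(CC=C)CC[C@@H]([C@H](C)CCC=C(C)C)C1C(O)CO[Si](C)(C)C(C)(C)C | intermediate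
14 | (2R,5S)-6-[(tert-butyldimethylsilyloxy)acetyl]-2-methyl-5-[(2R)-6-methylhept-5-en-2-yl]-2-(prop-2-en-1-yl)cyclohexan-1-one (C6 epimers and enol forms) | O=C1[C@@](C)(CC=C)CC[C@@H]([C@H](C)CCC=C(C)C)C1C(=O)CO[Si](C)(C)C(C)(C)C | intermediate
15 | (2S,3S,6R)-2-[(tert-butyldimethylsilyloxy)acetyl]-2-(hydroxymethyl)-6-methyl-3-[(2R)-6-methylhept-5-en-2-yl]-6-(prop-2-en-1-yl)cyclohexan-1-one | O=C1[C@@](C)(CC=C)CC[C@@H]([C@H](C)CCC=C(C)C)[C@@]1(CO)C(=O)CO[Si](C)(C)C(C)(C)C | intermediate
16 | (2S,3S,6R)-2-[(tert-butyldimethylsilyloxy)acetyl]-2-[(tert-butyldimethylsilyloxy)methyl]-6-methyl-3-[(2R)-6-methylhept-5-en-2-yl]-6-(prop-2-en-1-yl)cyclohexan-1-one | O=C1[C@@](C)(CC=C)CC[C@@H]([C@H](C)CCC=C(C)C)[C@@]1(CO[Si](C)(C)C(C)(C)C)C(=O)CO[Si](C)(C)C(C)(C)C | intermediate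
17 | (2S,3S,6R)-2-[3-(tert-butyldimethylsilyloxy)prop-1-en-2-yl]-2-[(tert-butyldimethylsilyloxy)methyl]-6-methyl-3-[(2R)-6-methylhept-5-en-2-yl]-6-(prop-2-en-1-yl)cyclohexan-1-one | O=C1[C@@](C)(CC=C)CC[C@@H]([C@H](C)CCC=C(C)C)[C@@]1(CO[Si](C)(C)C(C)(C)C)C(=C)CO[Si](C)(C)C(C)(C)C | intermediate
18 | (1R,5S,6S)-4,5-bis[(tert-butyldimethylsilyloxy)methyl]-1-methyl-6-[(2R)-6-methylhept-5-en-2-yl]bicyclo[3.3.1]non-3-en-9-one | O=C1[C@@]2(C)CC=C(CO[Si](C)(C)C(C)(C)C)[C@]1(CO[Si](C)(C)C(C)(C)C)[C@H]([C@H](C)CCC=C(C)C)CC2 | intermediate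
19 | (1R,5S,6S,9R)-4,5-bis[(tert-butyldimethylsilyloxy)methyl]-1-methyl-6-[(2R)-6-methylhept-5-en-2-yl]bicyclo[3.3.1]non-3-en-9-ol | O[C@@H]1[C@@]2(C)CC=C(CO[Si](C)(C)C(C)(C)C)[C@]1(CO[Si](C)(C)C(C)(C)C)[C@H]([C@H](C)CCC=C(C)C)CC2 | intermediate
20 | (1R,5S,6S,9R)-4,5-bis[(tert-butyldimethylsilyloxy)methyl]-1-methyl-6-[(2R)-6-methylhept-5-en-2-yl]bicyclo[3.3.1]non-3-en-9-yl acetate | CC(=O)O[C@@H]1[C@@]2(C)CC=C(CO[Si](C)(C)C(C)(C)C)[C@]1(CO[Si](C)(C)C(C)(C)C)[C@H]([C@H](C)CCC=C(C)C)CC2 | intermediate
21 | (1R,5S,6S,9R)-4,5-bis(hydroxymethyl)-1-methyl-6-[(2R)-6-methylhept-5-en-2-yl]bicyclo[3.3.1]non-3-en-9-yl acetate | CC(=O)O[C@@H]1[C@@]2(C)CC=C(CO)[C@]1(CO)[C@H]([C@H](C)CCC=C(C)C)CC2 | intermediate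
22 | (1R,5R,6S,9R)-4,5-diformyl-1-methyl-6-[(2R)-6-methylhept-5-en-2-yl]bicyclo[3.3.1]non-3-en-9-yl acetate (CNP0299929.2) | CC(=O)O[C@@H]1[C@@]2(C)CC=C(C=O)[C@]1(C=O)[C@H]([C@H](C)CCC=C(C)C)CC2 | target

Total step count: 15. Longest linear sequence: 15 steps, from (R)-citronellal 1 to 22.

**Steps most likely to fail**

Step 11 (key ring closure). The alkylidene loaded at C3 may fail to add across the crowded 1,1-disubstituted alkene beside the quaternary C5, so that intermolecular coupling of allyl termini or double-bond migration in the allyl group takes over. The fallback sets out from diketone 16 and returns at 18, and closes ring A by stoichiometric alkylidene-mediated olefin metathesis/carbonyl olefination. Mo(=CHCMe2Ph)(=N-2,6-i-Pr2C6H3)[OCMe(CF3)2]2 (1 equiv, benzene, rt) should exchange onto the allyl terminus of 16, and the resulting C3 alkylidene should then olefinate the C4 ketone in a Wittig-like step. This forms C3=C4 directly, needs no 1,1-disubstituted alkene and leaves out step 10. The C9 carbonyl cannot react this way because the ring would be four-membered. No compound outside the list is formed.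

Step 5 (C1 allylation). Facial selectivity may be poor, because the C6 substituent is remote and equatorial attack through a twist-boat can compete; the C1 epimer cannot be bridged later. The fallback sets out from enone 7 and returns at 10. The enolate 9, made as in step 5, is trapped on oxygen with allyl chloroformate to give the allyl enol carbonate F1. Pd2(dba)3 with (R)-t-Bu-PHOX in THF at rt then effects a decarboxylative allylic alkylation of the Tsuji type. Here the chiral palladium π-allyl complex, not the ring, selects the enolate face. The ligand enantiomer is the one that gives the (R)-configured quaternary carbon in the parent 2-methylcyclohexanone series.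

Step 10 (methylenation). The neopentyl C4 carbonyl may be too shielded for the titanium methylidene; slow reaction would open the way to methylenation at C9 or to cleavage of the C4–C5 bond of the non-enolisable 1,3-diketone. The fallback sets out from 16 and returns at 17 by a two-stage Peterson olefination. Me3SiCH2Li with CeCl3 (THF, −78 °C) adds to the C4 ketone to give the β-hydroxysilane F2. BF3·OEt2 (cat., CH2Cl2, −20 °C) then induces anti-elimination to the 1,1-disubstituted alkene of 17.

**Further compounds**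

F0 | step 11 | none | none
F1 | step 5 | prop-2-en-1-yl (5R)-2-methyl-5-[(2R)-6-methylhept-5-en-2-yl]cyclohex-1-en-1-yl carbonate | C=CCOC(=O)OC1=C(C)CC[C@@H]([C@H](C)CCC=C(C)C)C1
F2 | step 10 | (2R,3S,6R)-2-[1-(tert-butyldimethylsilyloxy)-2-hydroxy-3-(trimethylsilyl)propan-2-yl]-2-[(tert-butyldimethylsilyloxy)methyl]-6-methyl-3-[(2R)-6-methylhept-5-en-2-yl]-6-(prop-2-en-1-yl)cyclohexan-1-one (both carbinol epimers) | O=C1[C@@](C)(CC=C)CC[C@@H]([C@H](C)CCC=C(C)C)[C@@]1(CO[Si](C)(C)C(C)(C)C)C(O)(C[Si](C)(C)C)CO[Si](C)(C)C(C)(C)C
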